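The isoflavone is cut at the C3–C4 bond. C3 bears ring B and sits between the C4 ketone and the C2 methine of ring C, so it corresponds to the nucleophilic carbon of a 2,4,5-trimethoxyphenylacetaldehyde enamine, and C4 to the acyl carbon of a ring A salicyloyl chloride. One C-acylation therefore joins ring A to the complete C2–C3–ring B unit, with C2 already an aminomethylene at the aldehyde oxidation level. The acyl partner is an O-acetylated, prenylated 6-hydroxy-2,4-dimethoxybenzoyl chloride whose substitution pattern is fixed by the symmetry of 3,5-dimethoxyphenol. Deacetylation then lets the phenoxide close ring C, and chelation-controlled demethylation frees the C5 hydroxyl.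

Key step: step 11

Remark: the prenyl group must lie between the two methoxy groups of ring A (para to the phenol oxygen) to end up at C6; it is therefore placed by directed lithiation of a silyl ether, because phenoxide C-alkylation would favour the ortho position and lead to the C8 isomer.

Step 1
Reactants: 1 3,5-dimethoxyphenol
Product: 2 (3,5-dimethoxyphenoxy)triisopropylsilane
Conditions: TIPSCl, imidazole, DMF, rt
Reagents that add atoms: triisopropylsilyl chloride, CC(C)[Si](Cl)(C(C)C)C(C)C
Why: Imidazole-promoted O-silylation gives a bulky, non-directing silyl ether that tolerates n-BuLi and leaves the carbon between the two methoxy groups as the only doubly activated site.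

Step 2
Reactants: 2 (3,5-dimethoxyphenoxy)triisopropylsilane; 3 prenyl bromide
Product: 5 [3,5-dimethoxy-4-(3-methylbut-2-en-1-yl)phenoxy]triisopropylsilane, via aryllithium 4 (not isolated)
Conditions: n-BuLi, THF, 0 °C → rt; then CuBr·SMe2 (10 mol %), 3, −78 °C → rt
Reagents that add atoms: none
Why: Directed ortho-metalation takes place at the carbon flanked by both methoxy groups, and copper-catalysed alkylation of the aryllithium at the primary carbon of the allylic bromide puts the prenyl group para to the silyloxy group, the position that becomes C6.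

Step 3
Reactants: 5 [3,5-dimethoxy-4-(3-methylbut-2-en-1-yl)phenoxy]triisopropylsilane
Product: 6 3,5-dimethoxy-4-(3-methylbut-2-en-1-yl)phenol
Conditions: TBAF, AcOH, THF, 0 °C
Reagents that add atoms: none
Why: Buffered fluoride desilylation frees the phenol under near-neutral conditions that leave the prenyl alkene and the methyl ethers untouched.

Step 4
Reactants: 6 3,5-dimethoxy-4-(3-methylbut-2-en-1-yl)phenol
Product: 7 6-hydroxy-2,4-dimethoxy-3-(3-methylbut-2-en-1-yl)benzaldehyde
Conditions: MgCl2, Et3N, (CH2O)n, MeCN, reflux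
Reagents that add atoms: formaldehyde (as paraformaldehyde), C=O
Why: Magnesium-phenoxide-directed ortho-formylation (Casnati–Skattebøl reaction) is non-acidic and strictly ortho-selective, and because the two ortho positions are equivalent and the para position is blocked only one aldehyde can form.

Step 5
Reactants: 7 6-hydroxy-2,4-dimethoxy-3-(3-methylbut-2-en-1-yl)benzaldehyde
Product: 8 2-formyl-3,5-dimethoxy-4-(3-methylbut-2-en-1-yl)phenyl acetate
Conditions: Ac2O, Et3N, DMAP (cat.), CH2Cl2, 0 °C → rt
Reagents that add atoms: acetic anhydride, CC(=O)OC(C)=O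
Why: DMAP-catalysed O-acetylation masks the future O1 before the oxidation, so the electron-rich phenol is neither chlorinated in the next step nor free to compete as a nucleophile during acyl chloride formation and acylation.

Step 6
Reactants: 8 2-formyl-3,5-dimethoxy-4-(3-methylbut-2-en-1-yl)phenyl acetate
Product: 9 6-acetoxy-2,4-dimethoxy-3-(3-methylbut-2-en-1-yl)benzoic acid
Conditions: NaClO2, NaH2PO4, 2-methyl-2-butene (large excess), t-BuOH/THF/H2O, 0 °C → rt; cold work-up at pH 4
Reagents that add atoms: sodium chlorite, [Na+].[O-]Cl=O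
Why: Lindgren–Pinnick chlorite oxidation converts the aldehyde to the acid in a buffered medium in which the aryl acetate is stable, while the excess sacrificial alkene intercepts HOCl before it can reach the prenyl group or the arene.

Step 7
Reactants: 9 6-acetoxy-2,4-dimethoxy-3-(3-methylbut-2-en-1-yl)benzoic acid
Product: 10 6-acetoxy-2,4-dimethoxy-3-(3-methylbut-2-en-1-yl)benzoyl chloride
Conditions: 1-chloro-N,N,2-trimethylprop-1-en-1-amine (Ghosez reagent), CH2Cl2, 0 °C → rt; concentrate and use crude
Reagents that add atoms: 1-chloro-N,N,2-trimethylprop-1-en-1-amine, CC(C)=C(Cl)N(C)C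
Why: The α-chloroenamine converts the acid to the acyl chloride under neutral conditions with a neutral amide as the only by-product, so no HCl is available to add to the prenyl alkene or to cleave the acetate.

Step 8
Reactants: 11 2,4,5-trimethoxybenzaldehyde
Product: 12 1,2,4-trimethoxy-5-(2-methoxyethenyl)benzene (E/Z mixture)
Conditions: Ph3P(CH2OMe)Cl, KOtBu, THF, 0 °C → rt
Reagents that add atoms: (methoxymethyl)triphenylphosphonium chloride, COC[P+](c1ccccc1)(c1ccccc1)c1ccccc1.[Cl-]
Why: Wittig methoxymethylenation adds the one carbon that becomes C2, and both enol ether isomers hydrolyse to the same aldehyde.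

Step 9
Reactants: 12 1,2,4-trimethoxy-5-(2-methoxyethenyl)benzene
Product: 13 2-(2,4,5-trimethoxyphenyl)acetaldehyde
Conditions: 2 M aq. HCl, THF, rt; used at once
Reagents that add atoms: water, O
Why: Mild acid hydrolysis of the enol ether releases the arylacetaldehyde, which is carried forward immediately because electron-rich arylacetaldehydes self-condense on storage.

Step 10
Reactants: 13 2-(2,4,5-trimethoxyphenyl)acetaldehyde; 14 morpholine
Product: 15 4-[(E)-2-(2,4,5-trimethoxyphenyl)ethenyl]morpholine
Conditions: 4 Å molecular sieves, toluene, rt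
Reagents that add atoms: none
Why: Dehydrative condensation of the aldehyde with the secondary amine gives the enamine, and the E isomer is favoured because it is conjugated with the arene and avoids the steric clash of the Z form.

Step 11
Reactants: 10 6-acetoxy-2,4-dimethoxy-3-(3-methylbut-2-en-1-yl)benzoyl chloride; 15 4-[(E)-2-(2,4,5-trimethoxyphenyl)ethenyl]morpholine
Product: 16 (E)-1-[6-acetoxy-2,4-dimethoxy-3-(3-methylbut-2-en-1-yl)phenyl]-3-(morpholin-4-yl)-2-(2,4,5-trimethoxyphenyl)prop-2-en-1-one
Conditions: Et3N, CH2Cl2, 0 °C → 40 °C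
Reagents that add atoms: none
Why: The enamine attacks the acyl chloride through its aryl-bearing β-carbon, chloride departs, and Et3N deprotonates the resulting iminium ion to give the push–pull enaminone. This is a Stork enamine acylation with an aroyl chloride, the closest analogy being the C-acylation of β-aminostyrenes. Only the C3–C4 bond is formed: no ring is closed and no stereocentre is created, and the alkene geometry (drawn E) is labile and is erased in the next step. The step needs C- over N-acylation and reaction at the acyl chloride in preference to the aryl acetate; N-acylation is reversible and drains into the stabilised vinylogous amide, and the acyl chloride, which reacts through an acylium-like species stabilised by the ortho and para methoxy groups, is far more electrophilic than the acetate. The acetate keeps the future O1 masked, so ring C cannot close before it is intended to.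

Step 12
Reactants: 16 (E)-1-[6-acetoxy-2,4-dimethoxy-3-(3-methylbut-2-en-1-yl)phenyl]-3-(morpholin-4-yl)-2-(2,4,5-trimethoxyphenyl)prop-2-en-1-one
Product: 18 5,7-dimethoxy-6-(3-methylbut-2-en-1-yl)-3-(2,4,5-trimethoxyphenyl)-4H-chromen-4-one, via free phenol enaminone 17 (not isolated)
Conditions: K2CO3 (0.2 equiv), MeOH, rt → 40 °C
Reagents that add atoms: none
Why: Methoxide transesterification removes the aryl acetate and the liberated phenoxide adds to the enaminone β-carbon (6-endo-trig oxa-Michael addition), after which E1cB loss of morpholine gives the chromone, the standard closure of o-hydroxyaryl enaminones.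

Step 13
Reactants: 18 5,7-dimethoxy-6-(3-methylbut-2-en-1-yl)-3-(2,4,5-trimethoxyphenyl)-4H-chromen-4-one
Product: 19 5-hydroxy-7-methoxy-6-(3-methylbut-2-en-1-yl)-3-(2,4,5-trimethoxyphenyl)-4H-chromen-4-one
Conditions: BCl3 (1 M in CH2Cl2), CH2Cl2, −78 → 0 °C; quench into sat. aq. NaHCO3
Reagents that add atoms: none
Why: BCl3 chelates the C4 carbonyl and the peri C5 methoxy oxygen, so chloride cleaves only that methyl ether (chelation-controlled demethylation) and the other four methoxy groups remain, while low temperature and a bicarbonate quench keep acid away from the prenyl alkene.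

Compound list
1 | 3,5-dimethoxyphenol | COc1cc(O)cc(OC)c1 | starting material
2 | (3,5-dimethoxyphenoxy)triisopropylsilane | COc1cc(O[Si](C(C)C)(C(C)C)C(C)C)cc(OC)c1 | intermediate
3 | prenyl bromide (1-bromo-3-methylbut-2-ene) | CC(C)=CCBr | starting material
4 | [2,6-dimethoxy-4-(triisopropylsilyloxy)phenyl]lithium (not isolated) | COc1cc(O[Si](C(C)C)(C(C)C)C(C)C)cc(OC)c1[Li] | intermediate
5 | [3,5-dimethoxy-4-(3-methylbut-2-en-1-yl)phenoxy]triisopropylsilane | COc1cc(O[Si](C(C)C)(C(C)C)C(C)C)cc(OC)c1CC=C(C)C | intermediate
6 | 3,5-dimethoxy-4-(3-methylbut-2-en-1-yl)phenol | COc1cc(O)cc(OC)c1CC=C(C)C | intermediate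
7 | 6-hydroxy-2,4-dimethoxy-3-(3-methylbut-2-en-1-yl)benzaldehyde | COc1cc(O)c(C=O)c(OC)c1CC=C(C)C | intermediate
8 | 2-formyl-3,5-dimethoxy-4-(3-methylbut-2-en-1-yl)phenyl acetate | COc1cc(OC(C)=O)c(C=O)c(OC)c1CC=C(C)C | intermediate
9 | 6-acetoxy-2,4-dimethoxy-3-(3-methylbut-2-en-1-yl)benzoic acid | COc1cc(OC(C)=O)c(C(=O)O)c(OC)c1CC=C(C)C | intermediate
10 | 6-acetoxy-2,4-dimethoxy-3-(3-methylbut-2-en-1-yl)benzoyl chloride | COc1cc(OC(C)=O)c(C(Cl)=O)c(OC)c1CC=C(C)C | intermediate
11 | 2,4,5-trimethoxybenzaldehyde | COc1cc(OC)c(C=O)cc1OC | starting material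
12 | 1,2,4-trimethoxy-5-(2-methoxyethenyl)benzene (E/Z mixture) | COC=Cc1cc(OC)c(OC)cc1OC | intermediate
13 | 2-(2,4,5-trimethoxyphenyl)acetaldehyde | COc1cc(OC)c(CC=O)cc1OC | intermediate
14 | morpholine | C1COCCN1 | starting material
15 | 4-[(E)-2-(2,4,5-trimethoxyphenyl)ethenyl]morpholine | COc1cc(OC)c(/C=C/N2CCOCC2)cc1OC | intermediate
16 | (E)-1-[6-acetoxy-2,4-dimethoxy-3-(3-methylbut-2-en-1-yl)phenyl]-3-(morpholin-4-yl)-2-(2,4,5-trimethoxyphenyl)prop-2-en-1-one | COc1cc(OC(C)=O)c(C(=O)/C(=C/N2CCOCC2)c2cc(OC)c(OC)cc2OC)c(OC)c1CC=C(C)C | intermediate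
17 | (E)-1-[6-hydroxy-2,4-dimethoxy-3-(3-methylbut-2-en-1-yl)phenyl]-3-(morpholin-4-yl)-2-(2,4,5-trimethoxyphenyl)prop-2-en-1-one (not isolated) | COc1cc(O)c(C(=O)/C(=C/N2CCOCC2)c2cc(OC)c(OC)cc2OC)c(OC)c1CC=C(C)C | intermediate
18 | 5,7-dimethoxy-6-(3-methylbut-2-en-1-yl)-3-(2,4,5-trimethoxyphenyl)-4H-chromen-4-one | COc1cc(OC)c(-c2coc3cc(OC)c(CC=C(C)C)c(OC)c3c2=O)cc1OC | intermediate
19 | 5-hydroxy-7-methoxy-6-(3-methylbut-2-en-1-yl)-3-(2,4,5-trimethoxyphenyl)-4H-chromen-4-one | COc1cc(OC)c(-c2coc3cc(OC)c(CC=C(C)C)c(O)c3c2=O)cc1OC | target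

Total step count: 13. Longest linear sequence: 10 steps (steps 1–7, then 11–13); the ring B branch (steps 8–10) joins at step 11.

Steps most likely to fail

Step 11. The crowded 2,6-dioxygenated acyl chloride may react slowly, so that acylation at nitrogen, acetyl transfer from the aryl acetate to liberated morpholine, or hydrolysis of the enamine overtakes C–C bond formation. The fallback is the deoxybenzoin route; it sets out from 10 and 13 and comes back at 18. Pinnick oxidation of 13 would give 2-(2,4,5-trimethoxyphenyl)acetic acid F1, whose dianion (LDA, THF, −78 °C) would be acylated by 10 to give the β-keto acid F2. This should lose CO2 on mild acidic work-up to give the deoxybenzoin acetate F3, and K2CO3 in MeOH would then remove the acetate to give the o-hydroxy deoxybenzoin F4. Heating F4 with N,N-dimethylformamide dimethyl acetal in toluene would install C2 as the dimethylaminomethylene ketone F5, which should cyclise in the same flask with loss of dimethylamine to give 18.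

Step 13. The prenyl alkene may take part under the Lewis-acid conditions, either by hydrochlorination or by capture of the tertiary cation by the newly freed C5 oxygen to give a dimethylchroman. The fallback avoids ether cleavage altogether by carrying the C5 oxygen as a MOM ether; it sets out from 15 and 3 and comes back at 19.
- Ring A would be rebuilt from commercial 5-methoxyresorcinol: monosilylation (TIPSCl, imidazole) would give 3-methoxy-5-(triisopropylsilyloxy)phenol F6, and MOMCl with i-Pr2NEt would give the mixed ether F7.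
- Lithiation between the MOM and methoxy oxygens (n-BuLi) followed by alkylation with 3 as in step 2 would give the prenyl arene F8.
- A second MOM-directed lithiation (s-BuLi, TMEDA, −78 °C) and CO2 would give the benzoic acid F9, which the chloroenamine of step 7 would convert into the acyl chloride F10, used cold and at once.
- Acylation of 15 under the conditions of step 11 would give the silyloxy enaminone F11.
- TBAF would remove the silyl group and let the phenoxide close ring C to give the 5-O-MOM isoflavone F12, and HCl in MeOH at rt would remove the MOM group to give 19.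

Step 2. Allylic transposition during the alkylation (attack through the tertiary terminus to give the 1,1-dimethylallyl isomer) or bromine–lithium exchange with the allylic bromide may divert the aryllithium. The fallback sets out from 2 through 4 and comes back at 5. Aryllithium 4 would be alkylated with allyl bromide, for which both modes of attack give the same product, to give the allyl arene F13. Cross-metathesis with 2-methyl-2-butene (second-generation Grubbs catalyst, CH2Cl2, 40 °C) would then convert the allyl group into the prenyl group of 5.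

Further compounds
F1 | step 11 | 2-(2,4,5-trimethoxyphenyl)acetic acid | COc1cc(OC)c(CC(=O)O)cc1OC
F2 | step 11 | 3-[6-acetoxy-2,4-dimethoxy-3-(3-methylbut-2-en-1-yl)phenyl]-3-oxo-2-(2,4,5-trimethoxyphenyl)propanoic acid (racemic, not isolated) | COc1cc(OC(C)=O)c(C(=O)C(C(=O)O)c2cc(OC)c(OC)cc2OC)c(OC)c1CC=C(C)C
F3 | step 11 | 3,5-dimethoxy-4-(3-methylbut-2-en-1-yl)-2-[2-(2,4,5-trimethoxyphenyl)acetyl]phenyl acetate | COc1cc(OC(C)=O)c(C(=O)Cc2cc(OC)c(OC)cc2OC)c(OC)c1CC=C(C)C
F4 | step 11 | 1-[6-hydroxy-2,4-dimethoxy-3-(3-methylbut-2-en-1-yl)phenyl]-2-(2,4,5-trimethoxyphenyl)ethan-1-one | COc1cc(O)c(C(=O)Cc2cc(OC)c(OC)cc2OC)c(OC)c1CC=C(C)C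
F5 | step 11 | (E)-3-(dimethylamino)-1-[6-hydroxy-2,4-dimethoxy-3-(3-methylbut-2-en-1-yl)phenyl]-2-(2,4,5-trimethoxyphenyl)prop-2-en-1-one (not isolated) | COc1cc(O)c(C(=O)/C(=C/N(C)C)c2cc(OC)c(OC)cc2OC)c(OC)c1CC=C(C)C
F6 | step 13 | 3-methoxy-5-(triisopropylsilyloxy)phenol | COc1cc(O)cc(O[Si](C(C)C)(C(C)C)C(C)C)c1
F7 | step 13 | triisopropyl[3-methoxy-5-(methoxymethoxy)phenoxy]silane | COCOc1cc(OC)cc(O[Si](C(C)C)(C(C)C)C(C)C)c1
F8 | step 13 | triisopropyl[3-methoxy-5-(methoxymethoxy)-4-(3-methylbut-2-en-1-yl)phenoxy]silane | COCOc1cc(O[Si](C(C)C)(C(C)C)C(C)C)cc(OC)c1CC=C(C)C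
F9 | step 13 | 4-methoxy-2-(methoxymethoxy)-3-(3-methylbut-2-en-1-yl)-6-(triisopropylsilyloxy)benzoic acid | COCOc1c(C(=O)O)c(O[Si](C(C)C)(C(C)C)C(C)C)cc(OC)c1CC=C(C)C
F10 | step 13 | 4-methoxy-2-(methoxymethoxy)-3-(3-methylbut-2-en-1-yl)-6-(triisopropylsilyloxy)benzoyl chloride | COCOc1c(C(Cl)=O)c(O[Si](C(C)C)(C(C)C)C(C)C)cc(OC)c1CC=C(C)C
F11 | step 13 | (E)-1-[4-methoxy-2-(methoxymethoxy)-3-(3-methylbut-2-en-1-yl)-6-(triisopropylsilyloxy)phenyl]-3-(morpholin-4-yl)-2-(2,4,5-trimethoxyphenyl)prop-2-en-1-one | COCOc1c(C(=O)/C(=C/N2CCOCC2)c2cc(OC)c(OC)cc2OC)c(O[Si](C(C)C)(C(C)C)C(C)C)cc(OC)c1CC=C(C)C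
F12 | step 13 | 7-methoxy-5-(methoxymethoxy)-6-(3-methylbut-2-en-1-yl)-3-(2,4,5-trimethoxyphenyl)-4H-chromen-4-one | COCOc1c(CC=C(C)C)c(OC)cc2occ(-c3cc(OC)c(OC)cc3OC)c(=O)c12
F13 | step 2 | (4-allyl-3,5-dimethoxyphenoxy)triisopropylsilane | C=CCc1c(OC)cc(O[Si](C(C)C)(C(C)C)C(C)C)cc1OC
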